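**Retrosynthetic overview**
- Last bond: the C8–O ester, by acylation of the 8-hydroxy macrolactone with (E)-4-acetoxy-2-methylbut-2-enoic acid.
- Ten-membered carbocycle and α-methylene-γ-lactone together: CrCl2-mediated Barbier closure of C6–C7 (2-(bromomethyl)acrylate onto a (Z)-enal), then lactone C–O closure; the allyl bromide comes from a Baylis–Hillman homologation.
- Key disconnection (C–O): the furan-3(2H)-one O–C3 bond, made first, by a one-pot ring switch of an α-hydroxy-γ-butyrolactone with a lithium enyne acetylide (C1–C2, then 5-endo-dig oxa-Michael).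
- C10 is set by C–O bond formation (enolate hydroxylation anti to the C8 side arm), C8 comes from (R)-trityl glycidyl ether, and C6/C7 are set in the macrocyclisation.
- Ring order: temporary γ-lactone template → furanone → carbocycle plus α-methylene lactone.

Assumption: positions are named with germacrane numbering (C1 ketone, C2=C3 furanone alkene, C4=C5 Z alkene, C6 lactone carbinol, C8 acyloxy carbon, C10 quaternary carbon); the target is read as (6R,7R,8R,10S).

**Route**

Step 1
Reactants: 1 propanoic acid; 2 (R)-2-[(trityloxy)methyl]oxirane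
Product: 5 (5R)-3-methyl-5-[(trityloxy)methyl]oxolan-2-one (C3 epimers), via dilithium propanoate enediolate 3 (not isolated), via hydroxy acid 4 (not isolated)
Conditions: LiN(iPr)2 (2.2 equiv), THF, 0 °C; 2, 0 → 45 °C; AcOH; PPTS (cat.), toluene, 60 °C
Reagents that add atoms: none
Why: The carboxylic acid dianion opens the terminal epoxide at its CH2 carbon (SN2, so the purchased C8 stereocentre is untouched) and the γ-hydroxy acid lactonises under mild acid; the C3 epimers converge in step 2.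

Step 2
Reactants: 5
Product: 7 (3S,5R)-3-hydroxy-3-methyl-5-[(trityloxy)methyl]oxolan-2-one, via sodium enolate 6 (not isolated)
Conditions: NaN(SiMe3)2, THF, −78 °C; 3-phenyl-2-(phenylsulfonyl)oxaziridine, −78 °C; AcOH
Reagents that add atoms: 3-phenyl-2-(phenylsulfonyl)oxaziridine, O=S(=O)(N1OC1c1ccccc1)c1ccccc1
Why: Davis enolate hydroxylation; the electrophilic oxygen enters the planar lactone enolate anti to the bulky trityloxymethyl group, so this C–O bond sets C10 with the hydroxyl trans to the C8 side arm, as the target requires.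

Step 3
Reactants: 8 (Z)-3-methylpent-2-en-4-yn-1-ol
Product: 9 (Z)-tert-butyldimethyl[(3-methylpent-2-en-4-yn-1-yl)oxy]silane
Conditions: TBSCl, imidazole, CH2Cl2, 0 → 23 °C
Reagents that add atoms: tert-butyldimethylsilyl chloride, CC(C)(C)[Si](C)(C)Cl
Why: Standard silylation; it keeps the C6 oxygen from adding to the ynone of step 4 (furan formation), and the Z C4=C5 geometry is bought in with this vitamin A building block.

Step 4
Reactants: 9; 7
Product: 13 (S)-5-[(Z)-4-(tert-butyldimethylsilyloxy)but-2-en-2-yl]-2-[(R)-2-hydroxy-3-(trityloxy)propyl]-2-methylfuran-3(2H)-one, via lithium acetylide 10 (not isolated), via dilithium lactolate 11 (not isolated), via dihydroxy ynone 12 (not isolated)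
Conditions: 9 (2.3 equiv), n-BuLi (2.2 equiv), THF, −78 °C; 7, −78 → −40 °C; AcOH; then K2CO3, MeOH, 0 → 23 °C
Reagents that add atoms: none
Why: Proposed new method: a one-pot lactone-to-furanone ring switch, in which the acetylide adds once to the lactone carbonyl of the lithium alkoxide of 7 (the lactolate resists over-addition at low temperature), protonation lets the alkynyl lactol open to the α′-hydroxy ynone 12, and under K2CO3/MeOH the tertiary C10 alkoxide closes onto the ynone β-carbon by 5-endo-dig oxa-Michael addition (or by addition–elimination through the β-methoxy enone), so the lactone oxygen is released as the C8 hydroxyl and the C10 oxygen becomes the ring oxygen with both stereocentres untouched; the closest known chemistry is alkynyllithium addition to lactones or Weinreb amides followed by base- or gold-mediated cyclisation of isolated α′-hydroxy ynones to furan-3(2H)-ones.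

Step 5
Reactants: 13
Product: 14 (S)-2-[(R)-2-(tert-butyldimethylsilyloxy)-3-(trityloxy)propyl]-5-[(Z)-4-(tert-butyldimethylsilyloxy)but-2-en-2-yl]-2-methylfuran-3(2H)-one
Conditions: TBSOTf, 2,6-lutidine, CH2Cl2, −78 → 0 °C
Reagents that add atoms: tert-butyldimethylsilyl triflate, CC(C)(C)[Si](C)(C)OS(=O)(=O)C(F)(F)F
Why: Silylation of the secondary C8 alcohol; a silyloxy group (unlike an acyloxy group) is a poor leaving group, so the allylmetal of step 10 cannot undergo 1,4-elimination.

Step 6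
Reactants: 14
Product: 15 (S)-2-[(R)-2-(tert-butyldimethylsilyloxy)-3-hydroxypropyl]-5-[(Z)-4-hydroxybut-2-en-2-yl]-2-methylfuran-3(2H)-one
Conditions: CSA (0.2 equiv), MeOH/CH2Cl2 1:1, 0 → 23 °C
Reagents that add atoms: none
Why: Acid-catalysed methanolysis removes the trityl ether and the primary allylic silyl ether much faster than the hindered secondary C8 silyl ether, so both primary alcohols are freed in one operation.

Step 7
Reactants: 15
Product: 16 (R)-2-(tert-butyldimethylsilyloxy)-3-[(S)-2-methyl-3-oxo-5-[(Z)-4-oxobut-2-en-2-yl]-2,3-dihydrofuran-2-yl]propanal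
Conditions: DMP (3 equiv), NaHCO3, CH2Cl2, 0 → 23 °C
Reagents that add atoms: none
Why: Buffered Dess–Martin oxidation converts both primary alcohols to aldehydes without epimerising the α-silyloxy aldehyde (C8) or isomerising the Z enal.

Step 8
Reactants: 16; 17 methyl acrylate
Product: 18 methyl (4R)-4-(tert-butyldimethylsilyloxy)-3-hydroxy-2-methylidene-5-[(S)-2-methyl-3-oxo-5-[(Z)-4-oxobut-2-en-2-yl]-2,3-dihydrofuran-2-yl]pentanoate (C3 epimers)
Conditions: DABCO (1 equiv), 17 (20 equiv), MeOH (cat.), 23 °C, 48 h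
Reagents that add atoms: none
Why: Morita–Baylis–Hillman reaction; the activated aliphatic α-silyloxy aldehyde (C7) reacts, whereas the β,β-disubstituted conjugated enal (C6) is a very poor Baylis–Hillman electrophile; the new carbinol centre is lost in step 9.

Step 9
Reactants: 18
Product: 19 methyl (2Z,4R)-2-(bromomethyl)-4-(tert-butyldimethylsilyloxy)-5-[(S)-2-methyl-3-oxo-5-[(Z)-4-oxobut-2-en-2-yl]-2,3-dihydrofuran-2-yl]pent-2-enoate
Conditions: NBS, Me2S, CH2Cl2, −20 → 0 °C
Reagents that add atoms: N-bromosuccinimide, O=C1CCC(=O)N1Br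
Why: Corey–Kim-type activation of the Baylis–Hillman alcohol and SN2′ attack of bromide give the rearranged, thermodynamically preferred (Z)-2-(bromomethyl)enoate under conditions that leave the aldehyde alone.

Step 10
Reactants: 19
Product: 22 8-O-tert-butyldimethylsilyl ether of the 8-deacyl target (furanone-bridged ten-membered ring with 6,7-trans-fused α-methylene-γ-butyrolactone), via allylchromium dichloride 20 (not isolated), via dichlorochromium alkoxide 21 (not isolated)
Conditions: CrCl2 (6 equiv), THF, 0.002 M, slow addition, 23 °C; aq. NH4Cl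
Reagents that add atoms: none
Why: Intramolecular Barbier (Nozaki–Hiyama-type) allylation: divalent chromium inserts only into the allylic bromide and the γ-carbon (C7) adds to the aldehyde through a cyclic transition state; the Z C4=C5 bond and the furanone bridge are expected to hold H6 and H7 anti with the C8 silyloxy group on the outside, setting C6 and C7, and the alkoxide then closes the γ-lactone with loss of methanol, as in related germacranolide ring closures.

Step 11
Reactants: 22
Product: 23 8-deacyl target (free C8 alcohol; 6R,7R,8R,10S)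
Conditions: HF·pyridine, pyridine, THF, 0 → 23 °C
Reagents that add atoms: none
Why: Buffered fluoride desilylation frees the C8 alcohol without touching the α-methylene lactone or the furanone.

Step 12
Reactants: 24 (E)-4-acetoxy-2-methylbut-2-enal
Product: 25 (E)-4-acetoxy-2-methylbut-2-enoic acid
Conditions: NaClO2, NaH2PO4, 2-methylbut-2-ene, t-BuOH/H2O, 23 °C
Reagents that add atoms: sodium chlorite, [Na+].[O-]Cl=O
Why: Pinnick oxidation of the enal to the acid keeps the E alkene and the allylic acetate.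

Step 13
Reactants: 23; 25
Product: 26 CNP0387534.1 (target)
Conditions: DCC, DMAP (cat.), CH2Cl2, 0 → 23 °C
Reagents that add atoms: none
Why: Steglich esterification forms the C8–O ester with retention at C8, since only the acyl C–O bond is made.

**Compound list**
1 | propanoic acid | CCC(=O)O | starting material
2 | (R)-2-[(trityloxy)methyl]oxirane ((R)-trityl glycidyl ether) | C1[C@@H](O1)COC(c2ccccc2)(c2ccccc2)c2ccccc2 | starting material
3 | dilithium propanoate enediolate | [Li+].[Li+].CC=C([O-])[O-] | intermediate (not isolated)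
4 | (4R)-4-hydroxy-2-methyl-5-(trityloxy)pentanoic acid (C2 epimers) | CC(C[C@@H](O)COC(c1ccccc1)(c1ccccc1)c1ccccc1)C(=O)O | intermediate (not isolated)
5 | (5R)-3-methyl-5-[(trityloxy)methyl]oxolan-2-one (C3 epimers) | O=C1C(C)C[C@@H](O1)COC(c2ccccc2)(c2ccccc2)c2ccccc2 | intermediate
6 | sodium enolate of 5 | [Na+].[O-]C1=C(C)C[C@@H](O1)COC(c2ccccc2)(c2ccccc2)c2ccccc2 | intermediate (not isolated)
7 | (3S,5R)-3-hydroxy-3-methyl-5-[(trityloxy)methyl]oxolan-2-one | O=C1[C@](C)(C[C@@H](O1)COC(c2ccccc2)(c2ccccc2)c2ccccc2)O | intermediate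
8 | (Z)-3-methylpent-2-en-4-yn-1-ol | C#C/C(C)=C\CO | starting material
9 | (Z)-tert-butyldimethyl[(3-methylpent-2-en-4-yn-1-yl)oxy]silane | C#C/C(C)=C\CO[Si](C)(C)C(C)(C)C | intermediate
10 | lithium acetylide of 9 | [Li+].[C-]#C/C(C)=C\CO[Si](C)(C)C(C)(C)C | intermediate (not isolated)
11 | dilithium lactolate (alkynyl adduct at the lactone carbonyl of 7, both oxygens as lithium alkoxides) | [Li+].[Li+].[O-]C1(C#C/C(C)=C\CO[Si](C)(C)C(C)(C)C)[C@](C)(C[C@@H](O1)COC(c2ccccc2)(c2ccccc2)c2ccccc2)[O-] | intermediate (not isolated)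
12 | (2R,4S,8Z)-10-(tert-butyldimethylsilyloxy)-2,4-dihydroxy-4,8-dimethyl-1-(trityloxy)dec-8-en-6-yn-5-one | O=C(C#C/C(C)=C\CO[Si](C)(C)C(C)(C)C)[C@](C)(C[C@@H](O)COC(c1ccccc1)(c1ccccc1)c1ccccc1)O | intermediate (not isolated)
13 | (S)-5-[(Z)-4-(tert-butyldimethylsilyloxy)but-2-en-2-yl]-2-[(R)-2-hydroxy-3-(trityloxy)propyl]-2-methylfuran-3(2H)-one | CC(C)(C)[Si](C)(C)OC/C=C(/C)C1=CC(=O)[C@](C)(C[C@@H](O)COC(c2ccccc2)(c2ccccc2)c2ccccc2)O1 | intermediate
14 | (S)-2-[(R)-2-(tert-butyldimethylsilyloxy)-3-(trityloxy)propyl]-5-[(Z)-4-(tert-butyldimethylsilyloxy)but-2-en-2-yl]-2-methylfuran-3(2H)-one | CC(C)(C)[Si](C)(C)OC/C=C(/C)C1=CC(=O)[C@](C)(C[C@@H](O[Si](C)(C)C(C)(C)C)COC(c2ccccc2)(c2ccccc2)c2ccccc2)O1 | intermediate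
15 | (S)-2-[(R)-2-(tert-butyldimethylsilyloxy)-3-hydroxypropyl]-5-[(Z)-4-hydroxybut-2-en-2-yl]-2-methylfuran-3(2H)-one | OC/C=C(/C)C1=CC(=O)[C@](C)(C[C@@H](O[Si](C)(C)C(C)(C)C)CO)O1 | intermediate
16 | (R)-2-(tert-butyldimethylsilyloxy)-3-[(S)-2-methyl-3-oxo-5-[(Z)-4-oxobut-2-en-2-yl]-2,3-dihydrofuran-2-yl]propanal | O=C/C=C(/C)C1=CC(=O)[C@](C)(C[C@@H](O[Si](C)(C)C(C)(C)C)C=O)O1 | intermediate
17 | methyl acrylate | C=CC(=O)OC | starting material
18 | methyl (4R)-4-(tert-butyldimethylsilyloxy)-3-hydroxy-2-methylidene-5-[(S)-2-methyl-3-oxo-5-[(Z)-4-oxobut-2-en-2-yl]-2,3-dihydrofuran-2-yl]pentanoate (C3 epimers) | O=C/C=C(/C)C1=CC(=O)[C@](C)(C[C@@H](O[Si](C)(C)C(C)(C)C)C(O)C(=C)C(=O)OC)O1 | intermediate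
19 | methyl (2Z,4R)-2-(bromomethyl)-4-(tert-butyldimethylsilyloxy)-5-[(S)-2-methyl-3-oxo-5-[(Z)-4-oxobut-2-en-2-yl]-2,3-dihydrofuran-2-yl]pent-2-enoate | O=C/C=C(/C)C1=CC(=O)[C@](C)(C[C@@H](O[Si](C)(C)C(C)(C)C)/C=C(\CBr)C(=O)OC)O1 | intermediate
20 | allylchromium dichloride from 19 (CrCl2 in place of Br) | O=C/C=C(/C)C1=CC(=O)[C@](C)(C[C@@H](O[Si](C)(C)C(C)(C)C)/C=C(\C[Cr](Cl)Cl)C(=O)OC)O1 | intermediate (not isolated)
21 | dichlorochromium alkoxide of the ten-membered C6-hydroxy methyl ester (C6–C7 bond formed, lactone still open) | C=C(C(=O)OC)[C@H]1[C@H](O[Cr](Cl)Cl)/C=C(/C)C2=CC(=O)[C@](C)(C[C@H]1O[Si](C)(C)C(C)(C)C)O2 | intermediate (not isolated)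
22 | 8-O-tert-butyldimethylsilyl ether of the 8-deacyl target | C=C1C(=O)O[C@@H]2/C=C(/C)C3=CC(=O)[C@](C)(C[C@@H](O[Si](C)(C)C(C)(C)C)[C@@H]12)O3 | intermediate
23 | 8-deacyl target (6R,7R,8R,10S; free C8 alcohol) | C=C1C(=O)O[C@@H]2/C=C(/C)C3=CC(=O)[C@](C)(C[C@@H](O)[C@@H]12)O3 | intermediate
24 | (E)-4-acetoxy-2-methylbut-2-enal | O=C/C(C)=C/COC(C)=O | starting material
25 | (E)-4-acetoxy-2-methylbut-2-enoic acid | OC(=O)/C(C)=C/COC(C)=O | intermediate
26 | CNP0387534.1 | C=C1C(=O)O[C@@H]2/C=C(/C)C3=CC(=O)[C@](C)(C[C@@H](OC(=O)/C(C)=C/COC(C)=O)[C@@H]12)O3 | target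

**Step count and risks**

Total step count: 13. Longest linear sequence: 11 (steps 1, 2, 4, 5, 6, 7, 8, 9, 10, 11, 13).

The three steps most likely to fail:

Step 4 (the proposed new ring switch). The risks are over-addition of the acetylide, a lactol that is slow to open, or methanol addition outrunning ring closure. The fallback uses only known chemistry; it sets out from 7 and comes back at 13. The lactone is opened with MeNH(OMe)·HCl and i-PrMgCl to the Weinreb amide diol F1. Both hydroxyls are silylated (TMSOTf, Et3N) to give the bis(trimethylsilyl) ether F2. Lithium acetylide 10 is added to give the isolated silylated ynone F3. K2CO3 in MeOH then removes both trimethylsilyl groups and effects the established base-mediated 5-endo-dig cyclisation of the α′-hydroxy ynone to 13.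

Step 8 (Baylis–Hillman reaction on the dialdehyde). The risks are a slow reaction, attack or Z/E isomerisation at the enal, and partial epimerisation at C8. The fallback avoids having both aldehydes present; it sets out from 14 and comes back at 19. Only the trityl group is removed (HCO2H/Et2O, 23 °C, 15 min) to give the C7 alcohol F4. DMP oxidation gives the mono-aldehyde F5. The Baylis–Hillman reaction with 17 is run there to give the adduct F6. NBS/Me2S gives the allylic bromide F7. The primary allylic silyl ether is cleaved selectively (HF·pyridine, pyridine, 0 °C) to the bromo alcohol F8, and MnO2 oxidation gives 19.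

Step 10 (macrocyclising Barbier reaction). The risks are oligomerisation and, above all, the wrong configuration at C6, since open-chain 2-(bromomethyl)enoates favour cis lactones. The fallback sets C6 by C–O bond formation instead; it sets out from 19 and comes back at 22. If ring closure (CrCl2, or Zn with aq. NH4Cl) gives mainly the C6-epimeric 6,7-cis lactone F9, this is opened with LiOH (THF/H2O, 0 °C) to the seco hydroxy acid F10. Mitsunobu lactonisation (PPh3, DIAD, toluene) then closes the C6–O bond with inversion to give 22.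

Further compounds
F1 | step 4 | (2S,4R)-2,4-dihydroxy-N-methoxy-N,2-dimethyl-5-(trityloxy)pentanamide | CON(C)C(=O)[C@](C)(C[C@@H](O)COC(c1ccccc1)(c1ccccc1)c1ccccc1)O
F2 | step 4 | (2S,4R)-N-methoxy-N,2-dimethyl-5-(trityloxy)-2,4-bis(trimethylsilyloxy)pentanamide | CON(C)C(=O)[C@](C)(C[C@@H](O[Si](C)(C)C)COC(c1ccccc1)(c1ccccc1)c1ccccc1)O[Si](C)(C)C
F3 | step 4 | (2R,4S,8Z)-10-(tert-butyldimethylsilyloxy)-4,8-dimethyl-1-(trityloxy)-2,4-bis(trimethylsilyloxy)dec-8-en-6-yn-5-one | O=C(C#C/C(C)=C\CO[Si](C)(C)C(C)(C)C)[C@](C)(C[C@@H](O[Si](C)(C)C)COC(c1ccccc1)(c1ccccc1)c1ccccc1)O[Si](C)(C)C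
F4 | step 8 | (S)-2-[(R)-2-(tert-butyldimethylsilyloxy)-3-hydroxypropyl]-5-[(Z)-4-(tert-butyldimethylsilyloxy)but-2-en-2-yl]-2-methylfuran-3(2H)-one | CC(C)(C)[Si](C)(C)OC/C=C(/C)C1=CC(=O)[C@](C)(C[C@@H](O[Si](C)(C)C(C)(C)C)CO)O1
F5 | step 8 | (R)-2-(tert-butyldimethylsilyloxy)-3-[(S)-5-[(Z)-4-(tert-butyldimethylsilyloxy)but-2-en-2-yl]-2-methyl-3-oxo-2,3-dihydrofuran-2-yl]propanal | CC(C)(C)[Si](C)(C)OC/C=C(/C)C1=CC(=O)[C@](C)(C[C@@H](O[Si](C)(C)C(C)(C)C)C=O)O1
F6 | step 8 | methyl (4R)-4-(tert-butyldimethylsilyloxy)-5-[(S)-5-[(Z)-4-(tert-butyldimethylsilyloxy)but-2-en-2-yl]-2-methyl-3-oxo-2,3-dihydrofuran-2-yl]-3-hydroxy-2-methylidenepentanoate (C3 epimers) | CC(C)(C)[Si](C)(C)OC/C=C(/C)C1=CC(=O)[C@](C)(C[C@@H](O[Si](C)(C)C(C)(C)C)C(O)C(=C)C(=O)OC)O1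
F7 | step 8 | methyl (2Z,4R)-2-(bromomethyl)-4-(tert-butyldimethylsilyloxy)-5-[(S)-5-[(Z)-4-(tert-butyldimethylsilyloxy)but-2-en-2-yl]-2-methyl-3-oxo-2,3-dihydrofuran-2-yl]pent-2-enoate | CC(C)(C)[Si](C)(C)OC/C=C(/C)C1=CC(=O)[C@](C)(C[C@@H](O[Si](C)(C)C(C)(C)C)/C=C(\CBr)C(=O)OC)O1
F8 | step 8 | methyl (2Z,4R)-2-(bromomethyl)-4-(tert-butyldimethylsilyloxy)-5-[(S)-5-[(Z)-4-hydroxybut-2-en-2-yl]-2-methyl-3-oxo-2,3-dihydrofuran-2-yl]pent-2-enoate | OC/C=C(/C)C1=CC(=O)[C@](C)(C[C@@H](O[Si](C)(C)C(C)(C)C)/C=C(\CBr)C(=O)OC)O1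
F9 | step 10 | C6 epimer of 22 (6,7-cis-fused lactone) | C=C1C(=O)O[C@H]2/C=C(/C)C3=CC(=O)[C@](C)(C[C@@H](O[Si](C)(C)C(C)(C)C)[C@@H]12)O3
F10 | step 10 | seco hydroxy acid of F9 (ten-membered ring, C6 hydroxyl, 2-substituted acrylic acid at C7) | C=C(C(=O)O)[C@H]1[C@@H](O)/C=C(/C)C2=CC(=O)[C@](C)(C[C@H]1O[Si](C)(C)C(C)(C)C)O2
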